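**Plan**

1. Flavan numbering is used: ring C = O1-C2-C3-C4-C4a-C8a, ring A = C4a-C5-C6-C7-C8-C8a, ring B = the 4-hydroxyphenyl group on C2. Retrosynthetic cuts, in order: the two aryl O-Si bonds; the C4-OH bond (back to a C4-OMe helper); C3-C4 and O1-C2 of ring C together in one retro-[4+2]; last the 5-O-Si, C8-prenyl and 7-O-CH3 bonds on ring A.
2. Enabling feature: C4 is a benzylic, oxygen-bearing carbon on C4a. It lies ortho to O1 (on C8a) and to O5 and para to the 7-methoxy group, so O1=C8a-C4a=C4(OMe) is an easily reached alkoxy ortho-quinone methide of a salicylaldehyde. C2=C3 with ring B on C2 is a polarised, electron-rich styrene.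
3. Forward: rings A and B are bought. Ring A is dressed (7-OMe, 8-prenyl, 5-OTBS) with C4 at the aldehyde oxidation level, and ring B enters as a 4-silyloxystyrene. Ring C arises last, in a single cycloaddition that makes C3-C4 and O1-C2.
4. Stereochemistry: C2 (S) comes from a chiral imidodiphosphoric acid in the cycloaddition. C4 (R, 2,4-trans) comes from the quinone methide geometry in the same step. It is set again when the C4-OMe helper is hydrolysed, because water attacks the C4 cation pseudoaxially under control of C2 and of the peri 5-substituent.

Key step: step 5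

Assumption: the (S,S)-configured acid is taken to lead to the (2S) series. The sense of induction has to be assigned on the first cycloadduct, and the (R,R)-acid serves if it is the opposite one.

Step 1
Reactants: 1 2,4,6-trihydroxybenzaldehyde
Product: 2 2,6-dihydroxy-4-methoxybenzaldehyde
Conditions: MeI (1.0 equiv), K2CO3 (1.0 equiv), acetone, rt
Reagents that add atoms: iodomethane (MeI), CI
Why: Williamson O-methylation, in which the 4-hydroxyl (para to the formyl group) is the most acidic and the only one not held in a hydrogen bond to C=O, so one equivalent of base and MeI should alkylate it selectively.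

Step 2
Reactants: 2 2,6-dihydroxy-4-methoxybenzaldehyde; 3 prenyl bromide (1-bromo-3-methylbut-2-ene)
Product: 4 2,6-dihydroxy-4-methoxy-3-(3-methylbut-2-enyl)benzaldehyde
Conditions: KOH (1.1 equiv), MeOH, 0 °C to rt
Reagents that add atoms: none
Why: Nuclear C-prenylation of an acylphloroglucinol-type phenoxide, in which the protic medium masks the oxygen by hydrogen bonding so that the soft allylic bromide is taken up at a ring carbon, and because C3 and C5 of 2 are equivalent only one mono-C-prenyl isomer can form.

Step 3
Reactants: 4 2,6-dihydroxy-4-methoxy-3-(3-methylbut-2-enyl)benzaldehyde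
Product: 5 6-(tert-butyldimethylsilyloxy)-2-hydroxy-4-methoxy-3-(3-methylbut-2-enyl)benzaldehyde
Conditions: TBSCl (1.05 equiv), imidazole (2.2 equiv), DMF, 0 °C
Reagents that add atoms: tert-butyldimethylsilyl chloride (TBSCl), CC(C)(C)[Si](C)(C)Cl
Why: Sterically governed silyl ether formation, in which the hydroxyl flanked by CHO and H should be silylated in preference to the one wedged between CHO and the prenyl chain, leaving free exactly the oxygen that becomes O1.

Step 4
Reactants: 6 4-acetoxystyrene
Product: 8 4-(tert-butyldimethylsilyloxy)styrene, via 4-vinylphenol 7 (not isolated)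
Conditions: NaOMe (5 mol %), MeOH, 0 °C to rt; evaporate; then TBSCl (1.1 equiv), imidazole (2.2 equiv), DMF, 0 °C to rt
Reagents that add atoms: tert-butyldimethylsilyl chloride (TBSCl), CC(C)(C)[Si](C)(C)Cl
Why: Base-catalysed transesterification frees the polymerisation-prone phenol 7, which is silylated at once under standard imidazole conditions, and the silyl ether keeps ring B electron-rich as the cycloaddition requires.

Step 5
Reactants: 5 6-(tert-butyldimethylsilyloxy)-2-hydroxy-4-methoxy-3-(3-methylbut-2-enyl)benzaldehyde; 8 4-(tert-butyldimethylsilyloxy)styrene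
Product: 11 (2S,4R)-5-(tert-butyldimethylsilyloxy)-2-[4-(tert-butyldimethylsilyloxy)phenyl]-4,7-dimethoxy-8-(3-methylbut-2-enyl)chroman, via dimethyl acetal 9 (not isolated), via methoxy ortho-quinone methide 10 (not isolated)
Conditions: HC(OMe)3 (1.5 equiv), 8 (2 equiv), (S,S)-imidodiphosphoric acid built from two 3,3'-bis(2,4,6-triethylphenyl)-1,1'-bi-2-naphthol units (5 mol %), 4 Å molecular sieves, toluene, -20 °C
Reagents that add atoms: trimethyl orthoformate, COC(OC)OC
Why: Proposed new method: the chiral acid first lets 5 exchange with HC(OMe)3 to acetal 9, whose free C8a hydroxyl then pushes out methanol to give the acid-bound (Z)-alpha-methoxy ortho-quinone methide 10 (1-oxadiene O1=C8a-C4a=C4), and the electron-rich styrene 8 adds to it in an inverse-electron-demand, concerted but asynchronous [4+2] cycloaddition that forms C3-C4 (styrene CH2 onto the electrophilic methide carbon) and O1-C2 in one event. The closest known reaction types are the Sc(OTf)3-catalysed three-component union of salicylaldehydes, trimethyl orthoformate and electron-rich alkenes to racemic 4-methoxychromans and the imidodiphosphoric-acid-catalysed enantioselective intramolecular [4+2] of the same salicylaldehyde-derived alkoxy quinone methides with tethered alkenes, so that only the combination of an untethered styrene with enantiocontrol is new. Ring C (O1-C2-C3-C4-C4a-C8a) closes as a six-membered dihydropyran by intermolecular hetero-Diels-Alder addition, its regiochemistry fixed by polarity, and in the stepwise limit the second bond would be a 6-exo-trig capture of the para-silyloxybenzyl cation at C2 by O1. C2 is controlled by the catalyst, because the imidodiphosphate holds 10 by a hydrogen bond or ion pair at O1 inside its confined pocket, leaves one face of the oxadiene open and so decides which face of C4 and, through the endo orientation of ring B, which face of the styrene reacts, here taken as giving (2S). C4 is controlled by the substrate, because the peri 5-OTBS group forces the methoxy group of 10 into the inside (Z) position next to O1, and an inside substituent and an endo aryl group end on opposite faces, that is 2,4-trans (4R), which is also the isomer whose pseudoaxial C4 substituent escapes peri strain. The step needs site selectivity (secured by the silyl ether on the other ortho oxygen, so that only O1 can form the quinone methide and the 8-prenyl rather than the 6-prenyl series results), chemoselectivity for 8 over the prenyl double bond (8 is the far better pi-nucleophile, is used in excess, and the prenyl group cannot reach C4 within the molecule) and an acidity window in which acetal 9 ionises while ether 11, the aryl silyl ethers and the ortho-prenylphenol unit of 5 do not react.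

Step 6
Reactants: 11 (2S,4R)-5-(tert-butyldimethylsilyloxy)-2-[4-(tert-butyldimethylsilyloxy)phenyl]-4,7-dimethoxy-8-(3-methylbut-2-enyl)chroman
Product: 12 (2S,4R)-5-(tert-butyldimethylsilyloxy)-2-[4-(tert-butyldimethylsilyloxy)phenyl]-7-methoxy-8-(3-methylbut-2-enyl)chroman-4-ol
Conditions: pyridinium p-toluenesulfonate (10 mol %), THF/H2O 4:1, 0.01 M, 0 °C to rt
Reagents that add atoms: water, O
Why: SN1 solvolysis of a 2,4,6-trioxygenated benzylic ether (the reaction type behind the acid exchange of 4-alkoxyflavans), in which the planar C4 cation stabilised by O1, O5 and the 7-methoxy group is captured by the large excess of water along the pseudoaxial trajectory on the face opposite to the equatorial ring B, and since the pseudoaxial carbinol also avoids peri strain with 5-OTBS, kinetic and equilibrium control should both lead to (4R) from either C4 epimer of 11, while C2, the aryl silyl ethers and the prenyl group are not touched by this weak acid.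

Step 7
Reactants: 12 (2S,4R)-5-(tert-butyldimethylsilyloxy)-2-[4-(tert-butyldimethylsilyloxy)phenyl]-7-methoxy-8-(3-methylbut-2-enyl)chroman-4-ol
Product: 13 (2S,4R)-2-(4-hydroxyphenyl)-7-methoxy-8-(3-methylbut-2-enyl)chroman-4,5-diol (4,5,4'-trihydroxy-7-methoxy-8-prenylflavan)
Conditions: Bu4NF (2.2 equiv), AcOH (2.2 equiv), THF, 0 °C; pH 7 phosphate buffer work-up
Reagents that add atoms: none
Why: Fluoride-induced cleavage of both aryl silyl ethers under acetic acid buffering, conditions neither acidic enough to ionise C4-OH nor basic enough to open ring C through a para-quinone methide, so C2 and C4 should stay untouched.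

**Compound list**

1 | 2,4,6-trihydroxybenzaldehyde | O=Cc1c(O)cc(O)cc1O | starting material
2 | 2,6-dihydroxy-4-methoxybenzaldehyde | COc1cc(O)c(C=O)c(O)c1 | intermediate
3 | prenyl bromide (1-bromo-3-methylbut-2-ene) | CC(C)=CCBr | starting material
4 | 2,6-dihydroxy-4-methoxy-3-(3-methylbut-2-enyl)benzaldehyde | COc1cc(O)c(C=O)c(O)c1CC=C(C)C | intermediate
5 | 6-(tert-butyldimethylsilyloxy)-2-hydroxy-4-methoxy-3-(3-methylbut-2-enyl)benzaldehyde | COc1cc(O[Si](C)(C)C(C)(C)C)c(C=O)c(O)c1CC=C(C)C | intermediate
6 | 4-acetoxystyrene | C=Cc1ccc(OC(C)=O)cc1 | starting material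
7 | 4-vinylphenol | C=Cc1ccc(O)cc1 | intermediate
8 | 4-(tert-butyldimethylsilyloxy)styrene | C=Cc1ccc(O[Si](C)(C)C(C)(C)C)cc1 | intermediate
9 | 6-(tert-butyldimethylsilyloxy)-2-hydroxy-4-methoxy-3-(3-methylbut-2-enyl)benzaldehyde dimethyl acetal | COc1cc(O[Si](C)(C)C(C)(C)C)c(C(OC)OC)c(O)c1CC=C(C)C | intermediate
10 | (6Z)-5-(tert-butyldimethylsilyloxy)-3-methoxy-6-(methoxymethylidene)-2-(3-methylbut-2-enyl)cyclohexa-2,4-dien-1-one | CO/C=C1\C(=O)C(CC=C(C)C)=C(OC)C=C1O[Si](C)(C)C(C)(C)C | intermediate
11 | (2S,4R)-5-(tert-butyldimethylsilyloxy)-2-[4-(tert-butyldimethylsilyloxy)phenyl]-4,7-dimethoxy-8-(3-methylbut-2-enyl)chroman (2,4-trans) | COc1cc(O[Si](C)(C)C(C)(C)C)c2c(c1CC=C(C)C)O[C@H](c1ccc(O[Si](C)(C)C(C)(C)C)cc1)C[C@H]2OC | intermediate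
12 | (2S,4R)-5-(tert-butyldimethylsilyloxy)-2-[4-(tert-butyldimethylsilyloxy)phenyl]-7-methoxy-8-(3-methylbut-2-enyl)chroman-4-ol (2,4-trans) | COc1cc(O[Si](C)(C)C(C)(C)C)c2c(c1CC=C(C)C)O[C@H](c1ccc(O[Si](C)(C)C(C)(C)C)cc1)C[C@H]2O | intermediate
13 | (2S,4R)-2-(4-hydroxyphenyl)-7-methoxy-8-(3-methylbut-2-enyl)chroman-4,5-diol | COc1cc(O)c2c(c1CC=C(C)C)O[C@H](c1ccc(O)cc1)C[C@H]2O | target

Total step count: 7. Longest linear sequence: 6 (steps 1, 2, 3, 5, 6, 7).

**Steps most likely to fail**

Step 5 (bears the label).
- What may go wrong: weak facial discrimination on a sterically loaded, 2,6-disubstituted quinone methide; acid-induced oligomerisation of the styrene; or re-ionisation of the product at C4 followed by a second alkylation.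
- The fallback replaces catalyst control by a covalently bound auxiliary and a separation, and it uses only known chemistry. It sets out from 5 and 8.
- The ring closure is run as the Lewis-acid three-component reaction (Sc(OTf)3, 10 mol %, 4 Å molecular sieves, CH2Cl2, 0 °C), with (-)-menthol as the alcohol partner in place of the orthoformate.
- The two 2,4-trans cycloadducts, the (2S,4R)-4-menthyl ether F1 and the (2R,4S)-4-menthyl ether F2, are diastereomers. They are separated by chromatography or crystallisation.
- F1 is then hydrolysed under the conditions of step 6, which releases the auxiliary and brings the material back to the route at 12.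

Step 6.
- What may go wrong: loss of a proton from C3 of the C4 cation, Friedel-Crafts self-condensation of that cation with C6 of a second molecule, or an insufficient preference for pseudoaxial capture.
- The fallback avoids any heterolysis of the C4-O bond. It sets out from 5 and 8.
- Step 5 is run with triallyl orthoformate in place of trimethyl orthoformate and should give the (2S,4R)-4-allyl ether F3.
- The O-allyl bond is then cleaved by nickel-catalysed hydroalumination and elimination (NiCl2(dppp), 2 mol %, i-Bu2AlH, toluene, 0 °C; Rochelle salt work-up).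
- The C4 configuration set in the cycloaddition is thereby retained, and the route is rejoined at 12.

Step 2.
- What may go wrong: competing O-alkylation and double alkylation of the ambident phenoxide.
- The fallback moves the prenyl group onto carbon by sigmatropic shifts rather than by direct C-alkylation. It sets out from 2 and 3.
- Mono-O-prenylation (K2CO3, acetone, reflux) should give 2-hydroxy-4-methoxy-6-(3-methylbut-2-enyloxy)benzaldehyde F4.
- Heating F4 in N,N-diethylaniline at 190-200 °C triggers an aromatic Claisen rearrangement to the free ortho carbon, followed by a Cope shift to the para carbon.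
- This sequence delivers the normal prenyl group between OH and OMe and comes back to the route at 4.

**Further compounds**

F1 | step 5 | (2S,4R)-5-(tert-butyldimethylsilyloxy)-2-[4-(tert-butyldimethylsilyloxy)phenyl]-7-methoxy-4-[(1R,2S,5R)-menthyloxy]-8-(3-methylbut-2-enyl)chroman | COc1cc(O[Si](C)(C)C(C)(C)C)c2c(c1CC=C(C)C)O[C@H](c1ccc(O[Si](C)(C)C(C)(C)C)cc1)C[C@H]2O[C@@H]3C[C@H](C)CC[C@H]3C(C)C
F2 | step 5 | (2R,4S)-5-(tert-butyldimethylsilyloxy)-2-[4-(tert-butyldimethylsilyloxy)phenyl]-7-methoxy-4-[(1R,2S,5R)-menthyloxy]-8-(3-methylbut-2-enyl)chroman | COc1cc(O[Si](C)(C)C(C)(C)C)c2c(c1CC=C(C)C)O[C@@H](c1ccc(O[Si](C)(C)C(C)(C)C)cc1)C[C@@H]2O[C@@H]3C[C@H](C)CC[C@H]3C(C)C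
F3 | step 6 | (2S,4R)-4-allyloxy-5-(tert-butyldimethylsilyloxy)-2-[4-(tert-butyldimethylsilyloxy)phenyl]-7-methoxy-8-(3-methylbut-2-enyl)chroman | COc1cc(O[Si](C)(C)C(C)(C)C)c2c(c1CC=C(C)C)O[C@H](c1ccc(O[Si](C)(C)C(C)(C)C)cc1)C[C@H]2OCC=C
F4 | step 2 | 2-hydroxy-4-methoxy-6-(3-methylbut-2-enyloxy)benzaldehyde | COc1cc(O)c(C=O)c(OCC=C(C)C)c1
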